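At the reading of 5.00 h, the midnight flask shows target at 16.3% and starting material at 0.5%, and a choice has to be made for this same flask.

all flasks: starting material 0.020 M; temperature 35 °C
- midnight: reagent 0.050 M; protic impurity 2 mM; capture agent 6 mM; the very flask that is asked about, followed so far
- flask: reagent 0.0500 M; protic impurity 2.00 mM; capture agent 6.00 mM; time 5.0 h

- midnight (time / h: target / %, starting material / %): 0.417: 1.8, 38.2; 1.00: 5.5, 12.4; 2.00: 11.7, 2.8; 5.00: 16.3, 0.5

(readings scatter by 1 percentage point)

- target that was removed still counts
- the earlier runs do not show what temperature does; that part of a forecast is a guess
- additions bring no volume worth counting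

- elm: change nothing and wait 10 h more
- ash: at 5.0 h add reagent, 50.0% of the amount charged, then wait 10 h
- birch: at 5.0 h raise the temperature by 20 K, then wait 10 h
- cedar: at 5.0 h take out 90% of the target then present, then wait 10 h

- target, in percent of the starting material first charged, at 5.0 h
- which option adds most target ("none" when 2 percentage points or less is all one gets) (elm / ash / birch / cedar / none)
- target present, with what was taken out counted in, in percent of the starting material first charged, after ash
- target present, with what was taken out counted in, in percent of the starting material first charged, after cedar

By 2.00 h the midnight flask holds 2.8% of its starting material, so more of it has gone than has arrived as target. This reckoning takes that fast step as complete, with one reagent spent per starting material charged. That leaves 60.0% of the charged reagent free: this is the reagent left by the fast step, the upper end of this reckoning's bracket, an estimate and not a strict limit. For the lower end, the reagent is taken to pay once more for each target read and once each for the protic impurity and capture agent charged, which gives 37.5%, with no decay of the reagent counted. Yet target gained 6.2 percentage points between 1.00 h and 2.00 h, and 4.6 points in the 3.00 h after that. This reckoning therefore expects target to be leaking elsewhere and ash to gain little, with "now" at the reading, within 1 point.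

The forecast gives 16.5% (15.3% to 17.6%) for "now", 27% (20.5% to 34%) after ash and 17% (15.5% to 20%) after cedar, and it names ash as best. Its ground is that “active reagent has run out”, which places free reagent below the bracket. The two part here.

The flask gives 15.4% at 5.0 h, and the best option is birch, which adds 7.6 points. Cedar adds 4.2 points, ash −6.3 points and elm −7.2 points. Target counts 9.11% after ash and 19.6% after cedar.

    starting material + protic impurity → quenched substrate (k = 129 L mol⁻¹ h⁻¹, Ea = 66.0 kJ mol⁻¹)
    starting material + reagent → intermediate A (k = 39.0 L mol⁻¹ h⁻¹, Ea = 76.0 kJ mol⁻¹)
    starting material → side product (k = 0.375 h⁻¹, Ea = 99.0 kJ mol⁻¹)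
    target ⇌ isomer of the product (K = 7.00, k = 0.248 h⁻¹, Ea = 90.0 kJ mol⁻¹, ΔH = −80.0 kJ mol⁻¹)
    intermediate A ⇌ intermediate B (K = 0.968, k = 0.121 h⁻¹, Ea = 98.0 kJ mol⁻¹, ΔH = −37.0 kJ mol⁻¹)
    reagent + intermediate A → target (k = 4.20 L mol⁻¹ h⁻¹, Ea = 60.0 kJ mol⁻¹)
    capture agent + intermediate B → trapped intermediate (k = 236 L mol⁻¹ h⁻¹, Ea = 46.0 kJ mol⁻¹)
    (constants at 35 °C)

At 5.00 h the flask holds 58.6% of its reagent, between the two ends of the bracket, while the starting material, the limiting reagent, stands at 0.0152%. Part of the gain from birch comes from the undoing of intermediate B into intermediate A: in the run with that undoing taken away, birch brings 1.8 points instead of 7.6 points and no longer stands as best.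

For the neighbour flask with 0.034 M of starting material, the reagent left by the fast step comes to 32.0% of its charge. That computed flask holds 36% of its reagent at 5.0 h, more than the reckoning gives, with target at 11.2%.

Readings and results were generated by integration with constants of no real substance; noise was put on by code.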